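## Retrosynthetic overview

1. Target 22 comes from heptabenzyl ether 21 by hydrogenolysis; upper ring C is closed last, through the O1–C2 bond, by Mitsunobu inversion of triol 20.
2. Triol 20 comes from hydroxy amide 16 and aryl bromide 17: aryl ketone formation, then chelation-controlled reduction sets C2.
3. Hydroxy amide 16 comes from keto amide 15 by transfer hydrogenation with dynamic kinetic resolution, which sets C3 and C4 together.
4. Key disconnection, C3–C4: the Breslow intermediate (acyl anion) of glyoxamide 11 adds to o-quinone methide 14. 14 forms in the same flask from the C8-lithiated lower unit 7 and salicylaldehyde carbonate 9, which also makes the interflavan C4–C8 bond.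
5. Lower unit 7 comes from (+)-taxifolin, keeping its three rings and both stereocentres (5-OH and C4=O removed). Ring order: lower-unit rings from the chiral pool, upper ring A brought in as 9, upper ring C formed last.

Assumption: commercial (+)-taxifolin is the (2R,3R) enantiomer, and the ruthenium catalyst in step 9 shows the facial sense of the aryl-ketone model with the amide carbonyl in the place of the aryl group.

Abbreviation used in names: Fl = (2R,3S)-3,7-bis(benzyloxy)-2-[3,4-bis(benzyloxy)phenyl]chroman-8-yl (the lower unit bonded through C8). Locants C2, C3, C4 in the explanations are those of the upper flavan unit.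

## Route

Step 1
Reactants: 1 (+)-taxifolin
Product: 2 (2R,3R)-7,3',4'-tri-O-benzyltaxifolin
Conditions: BnBr (3.1 equiv), K2CO3, DMF, rt, Ar
Reagents that add atoms: benzyl bromide, BrCc1ccccc1
Why: Williamson etherification in which K2CO3 ionizes only the 7-, 3'- and 4'-phenols, the 5-OH being held in a hydrogen bond to the C4 carbonyl and the 3-OH being far less acidic; no stereocentre is touched.

Step 2
Reactants: 2 (2R,3R)-7,3',4'-tri-O-benzyltaxifolin
Product: 3 (2R,3R)-7,3',4'-tri-O-benzyltaxifolin 5-O-triflate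
Conditions: PhNTf2, K2CO3, DMF, 0 °C → rt, Ar
Reagents that add atoms: N-phenylbis(trifluoromethanesulfonimide), O=S(=O)(N(c1ccccc1)S(=O)(=O)C(F)(F)F)C(F)(F)F
Why: Phenoxide-selective sulfonyl transfer (aryl triflate formation) that leaves the secondary 3-OH alone.

Step 3
Reactants: 3 (2R,3R)-7,3',4'-tri-O-benzyltaxifolin 5-O-triflate
Product: 4 (2R,3R)-7,3',4'-tri-O-benzylfustin
Conditions: Pd(OAc)2 (5 mol %), Ph2P(CH2)3PPh2, HCO2H, Et3N, DMF, 70 °C
Reagents that add atoms: none
Why: Palladium-catalysed reductive cleavage of an aryl triflate with formate as hydride donor (oxidative addition to zerovalent palladium, decarboxylation of the formate, reductive elimination); ketone, benzyl ethers and both stereocentres are inert.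

Step 4
Reactants: 4 (2R,3R)-7,3',4'-tri-O-benzylfustin
Product: 6 (2R,3S)-7,3',4'-tri-O-benzylfisetinidol, via flavan-3,4-diol 5 (not isolated)
Conditions: NaBH4, THF–MeOH, 0 °C; then CF3CO2H, Et3SiH, CH2Cl2, 0 °C
Reagents that add atoms: none
Why: Carbonyl reduction followed by ionic hydrogenation, the 4-carbinol ionizing to a cation stabilized by the para 7-benzyloxy group and being trapped by Et3SiH; C2 and C3 keep their geometry (the descriptor at C3 changes from R to S only because C4 loses priority).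

Step 5
Reactants: 6 (2R,3S)-7,3',4'-tri-O-benzylfisetinidol
Product: 7 (2R,3S)-3,7,3',4'-tetra-O-benzylfisetinidol
Conditions: NaH, BnBr, n-Bu4NI (cat.), DMF, 0 °C → rt
Reagents that add atoms: benzyl bromide, BrCc1ccccc1
Why: Williamson etherification of the secondary alkoxide, which removes the only acidic proton before the organolithium chemistry.

Step 6
Reactants: 8 4-(benzyloxy)-2-hydroxybenzaldehyde
Product: 9 5-(benzyloxy)-2-formylphenyl tert-butyl carbonate
Conditions: Boc2O, i-Pr2NEt, 4-(dimethylamino)pyridine (cat.), THF, 0 °C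
Reagents that add atoms: di-tert-butyl dicarbonate, CC(C)(C)OC(=O)OC(=O)OC(C)(C)C
Why: Nucleophile-catalysed O-acylation of the phenol to the aryl carbonate that later serves as the internal leaving-group donor.

Step 7
Reactants: 10 4-acryloylmorpholine
Product: 11 2-(morpholin-4-yl)-2-oxoacetaldehyde
Conditions: O3, CH2Cl2–MeOH, −78 °C; Me2S; distilled and kept anhydrous
Reagents that add atoms: ozone, [O-][O+]=O
Why: Ozonolysis of the terminal alkene with reductive work-up gives the glyoxamide.

Step 8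
Reactants: 7 (2R,3S)-3,7,3',4'-tetra-O-benzylfisetinidol; 9 5-(benzyloxy)-2-formylphenyl tert-butyl carbonate; 11 2-(morpholin-4-yl)-2-oxoacetaldehyde
Product: 15 α-keto morpholine amide (both C4 epimers), via aryllithium 12 (not isolated), via phenoxide carbonate 13 (not isolated), via o-quinone methide 14 (not isolated)
Conditions: n-BuLi (n-C4H9Li, 1.1 equiv), THF, 0 °C; 9, −78 °C; then 11 (2 equiv), 3-benzyl-5-(2-hydroxyethyl)-4-methylthiazolium chloride (20 mol %), −78 °C → rt; aq NH4Cl
Reagents that add atoms: none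
Why: Proposed new method: directed ortho-lithiation between O1 and the 7-benzyloxy group gives 12, which adds to the aldehyde of 9, the carbonate group migrates to the new alkoxide and tert-butyl carbonate is expelled from phenoxide 13 to give o-quinone methide 14 (a known anionic cascade), and the LiOC(CH3)3 set free deprotonates the thiazolium salt so that the carbene turns glyoxamide 11 into a Breslow intermediate (acyl anion) that adds 1,4 to the methide carbon, joining the formyl carbon and the benzylic carbon (both normally electrophilic) and rearomatizing ring A; the closest known reactions are thiazolium-mediated acyl-anion additions to o-quinone methides, carbene-catalysed 1,6-hydroacylation of p-quinone methides and Stetter reactions of glyoxamides, and the new diarylmethine centre is formed without control and left epimerizable on purpose for step 9.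

Step 9
Reactants: 15 α-keto morpholine amide (both C4 epimers)
Product: 16 (2S,3S)-α-hydroxy morpholine amide
Conditions: RuCl(p-cymene)[(S,S)-TsNCH(Ph)CH(Ph)NH2] (3 mol %), HCO2H–Et3N (5:2), DMF, 40 °C
Reagents that add atoms: none
Why: Noyori–Ikariya asymmetric transfer hydrogenation run as a dynamic kinetic resolution (closest precedent: β-aryl α-keto esters), in which Et3N equilibrates the two epimers of 15 through the enol, the catalyst sets the carbinol as S, and only the epimer whose catalyst-preferred face is also the Felkin–Anh face (hydride anti to the bulky 2,6-dioxygenated flavanyl group) reacts fast, fixing the diarylmethine carbon as S with hydroxyl and flavanyl syn (3,4-trans after ring closure).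

Step 10
Reactants: 16 (2S,3S)-α-hydroxy morpholine amide; 17 4-bromo-1,2-bis(benzyloxy)benzene
Product: 19 (2S,3S)-α-hydroxy aryl ketone, via aryllithium 18 (not isolated)
Conditions: 17 (4 equiv), n-BuLi (n-C4H9Li, 4 equiv), THF, −78 °C; then 16, −78 → −20 °C; aq NH4Cl
Reagents that add atoms: none
Why: Bromine–lithium exchange then acylation of the aryllithium by the morpholine amide, whose chelated tetrahedral adduct (Weinreb-amide behaviour) survives until work-up so the ketone is not attacked twice; two equivalents of 18 only deprotonate the phenol and the alcohol, and neither stereocentre is acidic in the dianion.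

Step 11
Reactants: 19 (2S,3S)-α-hydroxy aryl ketone
Product: 20 (1R,2S,3S)-anti-diol phenol
Conditions: Zn(BH4)2 (ethereal stock solution), Et2O–THF, −20 °C; aq NH4Cl
Reagents that add atoms: none
Why: Chelation-controlled (Cram-chelate) reduction in which zinc ties the ketone and the neighbouring hydroxyl into a five-membered chelate and hydride enters anti to the bulky diarylmethyl group, giving the anti-1,2-diol, so the new benzylic carbinol is R.

Step 12
Reactants: 20 (1R,2S,3S)-anti-diol phenol
Product: 21 heptabenzyl ether of the target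
Conditions: PPh3, DIAD, THF, 0 °C
Reagents that add atoms: none
Why: Intramolecular Mitsunobu etherification in which the phenol, the only acidic OH, displaces the activated benzylic hydroxyl in a 6-exo SN2 closure with inversion, turning the (R)-carbinol into (S)-C2 and giving the 2,3-cis-3,4-trans ring C.

Step 13
Reactants: 21 heptabenzyl ether of the target
Product: 22 CNP0189433.2
Conditions: H2 (1 atm), Pd(OH)2/C, THF–MeOH, rt; Sephadex LH-20
Reagents that add atoms: none
Why: Hydrogenolysis of the seven benzyl ethers under neutral conditions, which leaves the 5-deoxy interflavan bond, the two pyran C–O bonds and all five stereocentres untouched.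

## Compound list

1 | (+)-taxifolin, (2R,3R)-2-(3,4-dihydroxyphenyl)-3,5,7-trihydroxychroman-4-one | O=C1c2c(O)cc(O)cc2O[C@H](c2ccc(O)c(O)c2)[C@H]1O | starting material
2 | (2R,3R)-7-(benzyloxy)-2-[3,4-bis(benzyloxy)phenyl]-3,5-dihydroxychroman-4-one | O=C1c2c(O)cc(OCc3ccccc3)cc2O[C@H](c2ccc(OCc3ccccc3)c(OCc3ccccc3)c2)[C@H]1O | intermediate
3 | (2R,3R)-7-(benzyloxy)-2-[3,4-bis(benzyloxy)phenyl]-3-hydroxy-4-oxochroman-5-yl trifluoromethanesulfonate | O=C1c2c(OS(=O)(=O)C(F)(F)F)cc(OCc3ccccc3)cc2O[C@H](c2ccc(OCc3ccccc3)c(OCc3ccccc3)c2)[C@H]1O | intermediate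
4 | (2R,3R)-7-(benzyloxy)-2-[3,4-bis(benzyloxy)phenyl]-3-hydroxychroman-4-one (tri-O-benzylfustin) | O=C1c2ccc(OCc3ccccc3)cc2O[C@H](c2ccc(OCc3ccccc3)c(OCc3ccccc3)c2)[C@H]1O | intermediate
5 | (2R,3S)-7-(benzyloxy)-2-[3,4-bis(benzyloxy)phenyl]chromane-3,4-diol, mixture of C4 epimers | OC1c2ccc(OCc3ccccc3)cc2O[C@H](c2ccc(OCc3ccccc3)c(OCc3ccccc3)c2)[C@H]1O | intermediate
6 | (2R,3S)-7-(benzyloxy)-2-[3,4-bis(benzyloxy)phenyl]chroman-3-ol (2,3-trans) | C1c2ccc(OCc3ccccc3)cc2O[C@H](c2ccc(OCc3ccccc3)c(OCc3ccccc3)c2)[C@H]1O | intermediate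
7 | (2R,3S)-3,7-bis(benzyloxy)-2-[3,4-bis(benzyloxy)phenyl]chromane (2,3-trans) | C1c2ccc(OCc3ccccc3)cc2O[C@H](c2ccc(OCc3ccccc3)c(OCc3ccccc3)c2)[C@H]1OCc1ccccc1 | intermediate
8 | 4-(benzyloxy)-2-hydroxybenzaldehyde | O=Cc1ccc(OCc2ccccc2)cc1O | starting material
9 | 5-(benzyloxy)-2-formylphenyl tert-butyl carbonate | O=Cc1ccc(OCc2ccccc2)cc1OC(=O)OC(C)(C)C | intermediate
10 | 4-acryloylmorpholine | C=CC(=O)N1CCOCC1 | starting material
11 | 2-(morpholin-4-yl)-2-oxoacetaldehyde (morpholine glyoxamide) | O=CC(=O)N1CCOCC1 | intermediate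
12 | Fl-lithium, the 8-lithio derivative of 7 | [Li]c1c(OCc2ccccc2)ccc2c1O[C@H](c1ccc(OCc3ccccc3)c(OCc3ccccc3)c1)[C@@H](OCc1ccccc1)C2 | intermediate
13 | lithium 5-(benzyloxy)-2-[(tert-butoxycarbonyloxy)(Fl)methyl]phenoxide, both carbinol epimers | [Li]Oc1cc(OCc2ccccc2)ccc1C(OC(=O)OC(C)(C)C)c1c(OCc2ccccc2)ccc2c1O[C@H](c1ccc(OCc3ccccc3)c(OCc3ccccc3)c1)[C@@H](OCc1ccccc1)C2 | intermediate
14 | 3-(benzyloxy)-6-[(Fl)methylidene]cyclohexa-2,4-dien-1-one (o-quinone methide) | O=C1C=C(OCc2ccccc2)C=CC1=Cc1c(OCc2ccccc2)ccc2c1O[C@H](c1ccc(OCc3ccccc3)c(OCc3ccccc3)c1)[C@@H](OCc1ccccc1)C2 | intermediate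
15 | 3-[4-(benzyloxy)-2-hydroxyphenyl]-3-(Fl)-1-(morpholin-4-yl)propane-1,2-dione, both C3 epimers (C4 of the upper unit), in equilibrium with its cyclic hemiketal | O=C(N1CCOCC1)C(=O)C(c1ccc(OCc2ccccc2)cc1O)c1c(OCc2ccccc2)ccc2c1O[C@H](c1ccc(OCc3ccccc3)c(OCc3ccccc3)c1)[C@@H](OCc1ccccc1)C2 | intermediate
16 | (2S,3S)-3-[4-(benzyloxy)-2-hydroxyphenyl]-3-(Fl)-2-hydroxy-1-(morpholin-4-yl)propan-1-one | O=C(N1CCOCC1)[C@@H](O)[C@@H](c1ccc(OCc2ccccc2)cc1O)c1c(OCc2ccccc2)ccc2c1O[C@H](c1ccc(OCc3ccccc3)c(OCc3ccccc3)c1)[C@@H](OCc1ccccc1)C2 | intermediate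
17 | 4-bromo-1,2-bis(benzyloxy)benzene | Brc1ccc(OCc2ccccc2)c(OCc2ccccc2)c1 | starting material
18 | [3,4-bis(benzyloxy)phenyl]lithium | [Li]c1ccc(OCc2ccccc2)c(OCc2ccccc2)c1 | intermediate
19 | (2S,3S)-1-[3,4-bis(benzyloxy)phenyl]-3-[4-(benzyloxy)-2-hydroxyphenyl]-3-(Fl)-2-hydroxypropan-1-one (may sit as the cyclic hemiketal) | O=C(c1ccc(OCc2ccccc2)c(OCc2ccccc2)c1)[C@@H](O)[C@@H](c1ccc(OCc2ccccc2)cc1O)c1c(OCc2ccccc2)ccc2c1O[C@H](c1ccc(OCc3ccccc3)c(OCc3ccccc3)c1)[C@@H](OCc1ccccc1)C2 | intermediate
20 | (1R,2S,3S)-1-[3,4-bis(benzyloxy)phenyl]-3-[4-(benzyloxy)-2-hydroxyphenyl]-3-(Fl)propane-1,2-diol (1,2-anti) | O[C@H](c1ccc(OCc2ccccc2)c(OCc2ccccc2)c1)[C@@H](O)[C@@H](c1ccc(OCc2ccccc2)cc1O)c1c(OCc2ccccc2)ccc2c1O[C@H](c1ccc(OCc3ccccc3)c(OCc3ccccc3)c1)[C@@H](OCc1ccccc1)C2 | intermediate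
21 | (2S,3S,4S)-7-(benzyloxy)-2-[3,4-bis(benzyloxy)phenyl]-4-(Fl)chroman-3-ol (2,3-cis-3,4-trans) | c1ccccc1COc1ccc2c(c1)O[C@@H](c1ccc(OCc3ccccc3)c(OCc3ccccc3)c1)[C@@H](O)[C@@H]2c1c(OCc2ccccc2)ccc2c1O[C@H](c1ccc(OCc3ccccc3)c(OCc3ccccc3)c1)[C@@H](OCc1ccccc1)C2 | intermediate
22 | CNP0189433.2, (2S,3S,4S)-2-(3,4-dihydroxyphenyl)-4-[(2R,3S)-2-(3,4-dihydroxyphenyl)-3,7-dihydroxychroman-8-yl]chromane-3,7-diol, ent-epifisetinidol-(4α→8)-fisetinidol | Oc1ccc2c(c1)O[C@@H](c1ccc(O)c(O)c1)[C@@H](O)[C@@H]2c1c(O)ccc2c1O[C@H](c1ccc(O)c(O)c1)[C@@H](O)C2 | target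

## Step count and weak points

Total: 13 steps. Longest linear sequence: 11 steps (1–5, then 8–13); steps 6 and 7 are one-step side branches.

Steps most likely to fail:

Step 8 (carbene-catalysed acyl-anion addition to a crowded, in situ o-quinone methide in the presence of stoichiometric lithium alkoxide). The fallback sets out from 7 and 9 and returns at 15. The o-quinone methide 14 is generated exactly as before but is trapped with a stoichiometric acyl-anion equivalent: the lithium salt (LiN(SiMe3)2, THF, −78 °C) of 1,3-dithian-2-yl(morpholin-4-yl)methanone F1, made by heating commercial ethyl 1,3-dithiane-2-carboxylate with morpholine. Stabilized carbanions are known to add to o-quinone methides formed by this cascade. The resulting dithiane adduct F2 is unmasked with Hg(ClO4)2 and CaCO3 in aqueous THF to give 15.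

Step 9 (the dynamic kinetic resolution must tell two aryl groups apart and the facial sense is inferred by analogy). The fallback sets out from 15 and returns at 16. 15 is reduced without a chiral catalyst, LiBH(s-Bu)3 in THF at −78 °C, where Felkin–Anh control operates and the diarylmethine does not epimerize. This gives the two hydroxy amides, 16 and its (2R,3R)-isomer F3, which are diastereomers because of the lower unit and are separated by chromatography. F3 is oxidized back to 15 with Dess–Martin periodinane and recycled.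

Step 12 (the electron-rich benzylic oxyphosphonium ion may ionize and lose stereospecificity, or the neighbouring hydroxyl may form an epoxide). The fallback sets out from 20 and returns at 21. The diol is activated as a cyclic orthoformate instead: HC(OEt)3, pyridinium p-toluenesulfonate, ClCH2CH2Cl, 60 °C. The derived 1,3-dioxolan-2-ylium ion is opened at the benzylic carbon by the phenol with inversion to give the 3-O-formate F4, and K2CO3 in MeOH removes the formate to give 21.

## Further compounds

F1 | step 8 | 1,3-dithian-2-yl(morpholin-4-yl)methanone | O=C(C1SCCCS1)N1CCOCC1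
F2 | step 8 | {2-[[4-(benzyloxy)-2-hydroxyphenyl](Fl)methyl]-1,3-dithian-2-yl}(morpholin-4-yl)methanone, both methine epimers | O=C(N1CCOCC1)C1(SCCCS1)C(c1ccc(OCc2ccccc2)cc1O)c1c(OCc2ccccc2)ccc2c1O[C@H](c1ccc(OCc3ccccc3)c(OCc3ccccc3)c1)[C@@H](OCc1ccccc1)C2
F3 | step 9 | (2R,3R)-3-[4-(benzyloxy)-2-hydroxyphenyl]-3-(Fl)-2-hydroxy-1-(morpholin-4-yl)propan-1-one | O=C(N1CCOCC1)[C@H](O)[C@H](c1ccc(OCc2ccccc2)cc1O)c1c(OCc2ccccc2)ccc2c1O[C@H](c1ccc(OCc3ccccc3)c(OCc3ccccc3)c1)[C@@H](OCc1ccccc1)C2
F4 | step 12 | (2S,3S,4S)-7-(benzyloxy)-2-[3,4-bis(benzyloxy)phenyl]-4-(Fl)chroman-3-yl formate | c1ccccc1COc1ccc2c(c1)O[C@@H](c1ccc(OCc3ccccc3)c(OCc3ccccc3)c1)[C@@H](OC=O)[C@@H]2c1c(OCc2ccccc2)ccc2c1O[C@H](c1ccc(OCc3ccccc3)c(OCc3ccccc3)c1)[C@@H](OCc1ccccc1)C2
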